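**Retrosynthetic overview**
- The target comes from its nona-O-methyl ether by global demethylation. That ether comes from a triarylethylene by closing dihydrofuran ring 2 (O–C2', H–C3').
- The triarylethylene comes from an aryl ketone plus a 2,4-dimethoxybenzyl Grignard reagent. The ketone already carries the seven-membered ring, closed from a stilbene by Friedel–Crafts attack of ring A on C7b while the other dimethoxyphenyl ring is still a deactivated benzoyl group.
- The stilbene comes from a central aryl bromide and a styrylboronate (Suzuki). The bromide carries dihydrofuran ring 1, closed from a triarylethylene by a chiral Brønsted acid (first stereocentres).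
- That triarylethylene comes from a symmetric bis(2-hydroxybenzophenone) plus 4-methoxybenzyl Grignard. The bis-ketone comes from 1-bromo-3,5-dimethoxybenzene and two 3,5-dimethoxybenzoyl chlorides.
- Ring order: dihydrofuran 1, then the seven-membered ring, then dihydrofuran 2.

Labels: dihydrofuran 1 = O1, C2 (4-oxyphenyl), C3 (ring A); seven-membered ring = C7b (methine with the 2,4-dioxyphenyl group), C8b (CH2); dihydrofuran 2 = C2' (2,4-dioxyphenyl), C3' (3,5-dioxyphenyl). Target = (2R,3R,7bR,2'S,3'S). In the tetracyclic names, positions 1, 8, 9 and 16 are C3, C7b, C8b and C2.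

Chiral acid: of the two catalyst antipodes, the one that gives the (2R,3R) ring is meant in step 3, and the one that gives the (2'S,3'S) ring in step 8.

Step 1
Reactants: 1 1-bromo-3,5-dimethoxybenzene; 2 3,5-dimethoxybenzoyl chloride (2.3 equiv)
Product: 4 (2-bromo-4,6-dihydroxy-1,3-phenylene)bis[(3,5-dimethoxyphenyl)methanone], via bis-ketone dimethyl ether 3 (not isolated)
Conditions: AlCl3 (6 equiv), CH2Cl2, 0 → 40 °C; aq HCl
Reagents that add atoms: none
Why: Twofold Friedel–Crafts acylation goes para to a methoxy group and ortho to bromine on each side (the site between the two methoxy groups is the most hindered), and excess AlCl3 then cleaves only the two methyl ethers that chelate the new carbonyl groups (chelation-controlled O-demethylation).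

Step 2
Reactants: 4 (2-bromo-4,6-dihydroxy-1,3-phenylene)bis[(3,5-dimethoxyphenyl)methanone]; 5 4-methoxybenzylmagnesium chloride (3.1 equiv)
Product: 7 [2-bromo-3-[1-(3,5-dimethoxyphenyl)-2-(4-methoxyphenyl)ethenyl]-4,6-dihydroxyphenyl](3,5-dimethoxyphenyl)methanone (E/Z mixture), via tertiary carbinol 6 (not isolated)
Conditions: LaCl3·2LiCl (1 equiv), THF, −20 → 0 °C; aq NH4Cl; then pyridinium p-toluenesulfonate (5 mol%), CH2Cl2, 25 °C
Reagents that add atoms: none
Why: Grignard 1,2-addition to a 2-hydroxybenzophenone stops after one side because the remaining ketone is then conjugated with both magnesium phenoxides and much less electrophilic, and mild acid dehydrates the tertiary benzylic carbinol through its o-quinone methide to the achiral triarylethylene, so no stereocentre is carried forward.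

Step 3
Reactants: 7 [2-bromo-3-[1-(3,5-dimethoxyphenyl)-2-(4-methoxyphenyl)ethenyl]-4,6-dihydroxyphenyl](3,5-dimethoxyphenyl)methanone
Product: 8 [(2R,3R)-4-bromo-3-(3,5-dimethoxyphenyl)-6-hydroxy-2-(4-methoxyphenyl)-2,3-dihydro-1-benzofuran-5-yl](3,5-dimethoxyphenyl)methanone
Conditions: 3,3'-bis(2,4,6-triisopropylphenyl)-1,1'-binaphthyl-2,2'-diyl N-triflylphosphoramide (10 mol%, the enantiomer that furnishes 8), toluene, 5 Å MS, 0 → 25 °C
Reagents that add atoms: none
Why: Proposed new method: enantioselective Brønsted acid-catalysed 5-endo hydroalkoxylation of a 2-(1,2-diarylvinyl)phenol, in which the phenol OH hydrogen-bonds to the phosphoramide P=O while the acidic N–H delivers its proton to the diaryl-substituted alkene carbon inside the chiral pocket (enantio-determining, sets C3) and the resulting 4-methoxybenzylic cation/phosphoramidate ion pair collapses by O–C2 bond formation anti to the C3 aryl group (sets C2 trans), the E and Z isomers equilibrating through reversible unproductive protonation at C2 so that both pass through one transition state; the closest known reaction types are chiral imidodiphosphorimidate- and phosphoramide-catalysed asymmetric intramolecular hydroalkoxylation of alkenes and the racemic acid-catalysed cyclisation of 2-hydroxystilbenes to 2-aryl-2,3-dihydrobenzofurans.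

Step 4
Reactants: 9 2,4-dimethoxybenzaldehyde; 10 bis(4,4,5,5-tetramethyl-1,3,2-dioxaborolan-2-yl)methane
Product: 11 2-[(E)-2-(2,4-dimethoxyphenyl)ethenyl]-4,4,5,5-tetramethyl-1,3,2-dioxaborolane
Conditions: lithium 2,2,6,6-tetramethylpiperidide, THF, 0 °C; then 9, −78 → 25 °C
Reagents that add atoms: none
Why: Boron–Wittig olefination, in which the lithiated gem-diboronate adds to the aldehyde and syn-eliminates a borate to give the (E)-alkenylboronate.

Step 5
Reactants: 8 [(2R,3R)-4-bromo-3-(3,5-dimethoxyphenyl)-6-hydroxy-2-(4-methoxyphenyl)-2,3-dihydro-1-benzofuran-5-yl](3,5-dimethoxyphenyl)methanone; 11 2-[(E)-2-(2,4-dimethoxyphenyl)ethenyl]-4,4,5,5-tetramethyl-1,3,2-dioxaborolane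
Product: 12 [(2R,3R)-3-(3,5-dimethoxyphenyl)-4-[(E)-2-(2,4-dimethoxyphenyl)ethenyl]-6-hydroxy-2-(4-methoxyphenyl)-2,3-dihydro-1-benzofuran-5-yl](3,5-dimethoxyphenyl)methanone
Conditions: Pd(OAc)2 (5 mol%), 2-dicyclohexylphosphino-2',6'-dimethoxybiphenyl (10 mol%), K3PO4, toluene/H2O, 90 °C
Reagents that add atoms: none
Why: Suzuki–Miyaura coupling with a bulky electron-rich biarylphosphine that tolerates the di-ortho-substituted aryl bromide and the free phenol and keeps the E alkene geometry.

Step 6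
Reactants: 12 [(2R,3R)-3-(3,5-dimethoxyphenyl)-4-[(E)-2-(2,4-dimethoxyphenyl)ethenyl]-6-hydroxy-2-(4-methoxyphenyl)-2,3-dihydro-1-benzofuran-5-yl](3,5-dimethoxyphenyl)methanone
Product: 13 (1R,8R,16R)-11-(3,5-dimethoxybenzoyl)-8-(2,4-dimethoxyphenyl)-4,6-dimethoxy-16-(4-methoxyphenyl)-15-oxatetracyclo[8.6.1.0(2,7).0(14,17)]heptadeca-2(7),3,5,10(17),11,13-hexaen-12-ol
Conditions: CF3CO2H, CH2Cl2 (0.01 M), 0 → 25 °C
Reagents that add atoms: none
Why: Acid protonates the stilbene at the carbon attached to the central ring (the C7b cation is stabilised by the 2,4-dimethoxyphenyl group) and ring A on C3 closes the seven-membered ring by intramolecular Friedel–Crafts alkylation while the benzoyl-bound dimethoxyphenyl ring is deactivated, C7b being set by C3 because only the isomer with the C7b aryl group perpendicular to ring A and anti to its flanking methoxy group avoids allylic 1,3-strain (the same mode as the known acid cyclisation of ε-viniferin to ampelopsin B), and any reversible C2–O opening re-closes trans without touching C3.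

Step 7
Reactants: 13 (1R,8R,16R)-11-(3,5-dimethoxybenzoyl)-8-(2,4-dimethoxyphenyl)-4,6-dimethoxy-16-(4-methoxyphenyl)-15-oxatetracyclo[8.6.1.0(2,7).0(14,17)]heptadeca-2(7),3,5,10(17),11,13-hexaen-12-ol; 14 2,4-dimethoxybenzyl chloride
Product: 17 (1R,8R,16R)-11-[1-(3,5-dimethoxyphenyl)-2-(2,4-dimethoxyphenyl)ethenyl]-8-(2,4-dimethoxyphenyl)-4,6-dimethoxy-16-(4-methoxyphenyl)-15-oxatetracyclo[8.6.1.0(2,7).0(14,17)]heptadeca-2(7),3,5,10(17),11,13-hexaen-12-ol (E/Z mixture), via 2,4-dimethoxybenzylmagnesium chloride 15 (not isolated), via ring-fused tertiary carbinol 16 (not isolated)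
Conditions: 14, Mg, THF, 0 °C; then 13, LaCl3·2LiCl, THF, −20 → 25 °C; aq NH4Cl; then pyridinium p-toluenesulfonate (5 mol%), CH2Cl2, 25 °C
Reagents that add atoms: none
Why: The same Grignard addition–dehydration sequence as in step 2 on the one remaining ketone, the transient carbinol epimers converging on the triarylethylene.

Step 8
Reactants: 17 (1R,8R,16R)-11-[1-(3,5-dimethoxyphenyl)-2-(2,4-dimethoxyphenyl)ethenyl]-8-(2,4-dimethoxyphenyl)-4,6-dimethoxy-16-(4-methoxyphenyl)-15-oxatetracyclo[8.6.1.0(2,7).0(14,17)]heptadeca-2(7),3,5,10(17),11,13-hexaen-12-ol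
Product: 18 nona-O-methyl ether of CNP0283541.1 (all nine phenols as OMe; 2R,3R,7bR,2'S,3'S)
Conditions: 3,3'-bis(2,4,6-triisopropylphenyl)-1,1'-binaphthyl-2,2'-diyl N-triflylphosphoramide (10 mol%, the enantiomer that furnishes 18), toluene, 5 Å MS, −20 → 0 °C
Reagents that add atoms: none
Why: Proposed new method: second use of the hydroalkoxylation of step 3 with the antipodal acid, needed because the two dihydrofurans are mirror-related across the central ring, the proton being delivered to C3' under catalyst control (the existing centres are remote and bias the faces little) and the strongly stabilised 2,4-dimethoxybenzylic cation closing to the trans ring at a temperature that leaves dihydrofuran 1 untouched; the closest known reaction types are those named in step 3.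

Step 9
Reactants: 18 nona-O-methyl ether of CNP0283541.1
Product: 19 CNP0283541.1 (target)
Conditions: BBr3 (20 equiv), CH2Cl2, −78 → 25 °C; MeOH, then H2O
Reagents that add atoms: none
Why: Lewis-acid ether cleavage (boron complexation, then SN2 by bromide at methyl) frees the nine phenols, and the skeleton is the acid-stable form in which both dihydrofurans re-close trans, so no stereocentre changes.

**Compound list**
1 | 1-bromo-3,5-dimethoxybenzene | COc1cc(Br)cc(OC)c1 | starting material
2 | 3,5-dimethoxybenzoyl chloride | COc1cc(cc(OC)c1)C(Cl)=O | starting material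
3 | (2-bromo-4,6-dimethoxy-1,3-phenylene)bis[(3,5-dimethoxyphenyl)methanone] | COc1cc(OC)c(C(=O)c2cc(OC)cc(OC)c2)c(Br)c1C(=O)c1cc(OC)cc(OC)c1 | intermediate
4 | (2-bromo-4,6-dihydroxy-1,3-phenylene)bis[(3,5-dimethoxyphenyl)methanone] | Oc1cc(O)c(C(=O)c2cc(OC)cc(OC)c2)c(Br)c1C(=O)c1cc(OC)cc(OC)c1 | intermediate
5 | 4-methoxybenzylmagnesium chloride | COc1ccc(C[Mg]Cl)cc1 | starting material
6 | [2-bromo-3-[1-(3,5-dimethoxyphenyl)-1-hydroxy-2-(4-methoxyphenyl)ethyl]-4,6-dihydroxyphenyl](3,5-dimethoxyphenyl)methanone (racemic) | Oc1cc(O)c(C(=O)c2cc(OC)cc(OC)c2)c(Br)c1C(O)(Cc1ccc(OC)cc1)c1cc(OC)cc(OC)c1 | intermediate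
7 | [2-bromo-3-[1-(3,5-dimethoxyphenyl)-2-(4-methoxyphenyl)ethenyl]-4,6-dihydroxyphenyl](3,5-dimethoxyphenyl)methanone (E/Z mixture) | Oc1cc(O)c(C(=O)c2cc(OC)cc(OC)c2)c(Br)c1C(=Cc1ccc(OC)cc1)c1cc(OC)cc(OC)c1 | intermediate
8 | [(2R,3R)-4-bromo-3-(3,5-dimethoxyphenyl)-6-hydroxy-2-(4-methoxyphenyl)-2,3-dihydro-1-benzofuran-5-yl](3,5-dimethoxyphenyl)methanone | COc1ccc([C@@H]2Oc3cc(O)c(C(=O)c4cc(OC)cc(OC)c4)c(Br)c3[C@H]2c2cc(OC)cc(OC)c2)cc1 | intermediate
9 | 2,4-dimethoxybenzaldehyde | COc1ccc(C=O)c(OC)c1 | starting material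
10 | bis(4,4,5,5-tetramethyl-1,3,2-dioxaborolan-2-yl)methane | CC1(C)OB(CB2OC(C)(C)C(C)(C)O2)OC1(C)C | starting material
11 | 2-[(E)-2-(2,4-dimethoxyphenyl)ethenyl]-4,4,5,5-tetramethyl-1,3,2-dioxaborolane | COc1ccc(/C=C/B2OC(C)(C)C(C)(C)O2)c(OC)c1 | intermediate
12 | [(2R,3R)-3-(3,5-dimethoxyphenyl)-4-[(E)-2-(2,4-dimethoxyphenyl)ethenyl]-6-hydroxy-2-(4-methoxyphenyl)-2,3-dihydro-1-benzofuran-5-yl](3,5-dimethoxyphenyl)methanone | COc1ccc([C@@H]2Oc3cc(O)c(C(=O)c4cc(OC)cc(OC)c4)c(/C=C/c4ccc(OC)cc4OC)c3[C@H]2c2cc(OC)cc(OC)c2)cc1 | intermediate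
13 | (1R,8R,16R)-11-(3,5-dimethoxybenzoyl)-8-(2,4-dimethoxyphenyl)-4,6-dimethoxy-16-(4-methoxyphenyl)-15-oxatetracyclo[8.6.1.0(2,7).0(14,17)]heptadeca-2(7),3,5,10(17),11,13-hexaen-12-ol | COc1ccc([C@@H]2Oc3cc(O)c(C(=O)c4cc(OC)cc(OC)c4)c4c3[C@H]2c2cc(OC)cc(OC)c2[C@@H](c2ccc(OC)cc2OC)C4)cc1 | intermediate
14 | 2,4-dimethoxybenzyl chloride | COc1ccc(CCl)c(OC)c1 | starting material
15 | 2,4-dimethoxybenzylmagnesium chloride | COc1ccc(C[Mg]Cl)c(OC)c1 | intermediate
16 | (1R,8R,16R)-11-[1-(3,5-dimethoxyphenyl)-2-(2,4-dimethoxyphenyl)-1-hydroxyethyl]-8-(2,4-dimethoxyphenyl)-4,6-dimethoxy-16-(4-methoxyphenyl)-15-oxatetracyclo[8.6.1.0(2,7).0(14,17)]heptadeca-2(7),3,5,10(17),11,13-hexaen-12-ol (both carbinol epimers) | COc1ccc([C@@H]2Oc3cc(O)c(C(O)(Cc4ccc(OC)cc4OC)c4cc(OC)cc(OC)c4)c4c3[C@H]2c2cc(OC)cc(OC)c2[C@@H](c2ccc(OC)cc2OC)C4)cc1 | intermediate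
17 | (1R,8R,16R)-11-[1-(3,5-dimethoxyphenyl)-2-(2,4-dimethoxyphenyl)ethenyl]-8-(2,4-dimethoxyphenyl)-4,6-dimethoxy-16-(4-methoxyphenyl)-15-oxatetracyclo[8.6.1.0(2,7).0(14,17)]heptadeca-2(7),3,5,10(17),11,13-hexaen-12-ol (E/Z mixture) | COc1ccc([C@@H]2Oc3cc(O)c(C(=Cc4ccc(OC)cc4OC)c4cc(OC)cc(OC)c4)c4c3[C@H]2c2cc(OC)cc(OC)c2[C@@H](c2ccc(OC)cc2OC)C4)cc1 | intermediate
18 | nona-O-methyl ether of CNP0283541.1 (2R,3R,7bR,2'S,3'S) | COc1ccc([C@@H]2Oc3cc4c(c5c3[C@H]2c2cc(OC)cc(OC)c2[C@@H](c2ccc(OC)cc2OC)C5)[C@H](c2cc(OC)cc(OC)c2)[C@@H](c2ccc(OC)cc2OC)O4)cc1 | intermediate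
19 | CNP0283541.1 (2R,3R,7bR,2'S,3'S) | Oc1ccc([C@@H]2Oc3cc4c(c5c3[C@H]2c2cc(O)cc(O)c2[C@@H](c2ccc(O)cc2O)C5)[C@H](c2cc(O)cc(O)c2)[C@@H](c2ccc(O)cc2O)O4)cc1 | target

**Step count**
Total steps: 9. Longest linear sequence: 8 (steps 1, 2, 3, 5, 6, 7, 8, 9; step 4 is the convergent branch).

**Three steps most likely to fail**

The first is step 3, the proposed hydroalkoxylation, which may give low conversion or low enantioselectivity. Its fallback uses known chemistry, sets out from 4 and comes back at 8. One phenol of 4 is alkylated with 4-methoxybenzyl chloride (1 equiv, K2CO3, DMF) to the mono-(4-methoxybenzyl) ether F1. Hydrazine condenses with the ketone next to the new ether, the other ketone staying in its hydrogen-bonded chelate, to give the hydrazone F2. MnO2 oxidises F2 to the diaryldiazomethane F3, which is not isolated. Rh2(PTAD)4, dirhodium tetrakis[(1-adamantyl)(phthalimido)acetate] (enantiomer chosen for the required C3 configuration), then effects enantioselective intramolecular C–H insertion of the donor/donor carbene into the benzylic ether C–H bond, giving the cis-(2S,3R)-dihydrobenzofuran F4. CF3CO2H epimerises C2 through the 4-methoxybenzylic cation to the trans isomer 8.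

The second is step 8, the same new reaction on the most complex substrate, where the catalyst must override any substrate bias. Its fallback uses known chemistry, sets out from 13, comes back at 18 and bypasses step 7. The phenol of 13 is alkylated with 14 (K2CO3, DMF) to the 2,4-dimethoxybenzyl ether F5. Phosphazene base P4-t-Bu deprotonates the benzylic ether carbon, which adds to the neighbouring ketone and dehydrates on acidic work-up to the 2,3-diarylbenzofuran F6. Hydrogenation (H2, Pd on carbon) adds both hydrogens to one face and gives the cis-dihydrobenzofuran F7; facial selectivity here rests on the substrate and may be modest, so the cis diastereomers are separated by chromatography. CF3CO2H then epimerises C2' to trans, giving 18.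

The third is step 9, the ninefold demethylation, where BBr3 and the HBr it generates can ionise the benzylic C–O bonds and the C7b–aryl bond. The fallback sets out from 18 and comes back at 19: it replaces the Lewis-acid route by nucleophilic dealkylation with NaSC2H5 in DMF at 140 °C, an SN2 attack at each methyl group under basic conditions in which no benzylic cation can form. No new compound is formed (F0).

**Further compounds**
F1 | step 3 | [2-bromo-4-hydroxy-6-(4-methoxybenzyloxy)-1,3-phenylene]bis[(3,5-dimethoxyphenyl)methanone] | COc1ccc(COc2cc(O)c(C(=O)c3cc(OC)cc(OC)c3)c(Br)c2C(=O)c2cc(OC)cc(OC)c2)cc1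
F2 | step 3 | hydrazone of F1 at the ketone next to the benzyl ether | COc1ccc(COc2cc(O)c(C(=O)c3cc(OC)cc(OC)c3)c(Br)c2C(=NN)c2cc(OC)cc(OC)c2)cc1
F3 | step 3 | diaryldiazomethane from F2 | COc1ccc(COc2cc(O)c(C(=O)c3cc(OC)cc(OC)c3)c(Br)c2C(=[N+]=[N-])c2cc(OC)cc(OC)c2)cc1
F4 | step 3 | [(2S,3R)-4-bromo-3-(3,5-dimethoxyphenyl)-6-hydroxy-2-(4-methoxyphenyl)-2,3-dihydro-1-benzofuran-5-yl](3,5-dimethoxyphenyl)methanone (cis) | COc1ccc([C@H]2Oc3cc(O)c(C(=O)c4cc(OC)cc(OC)c4)c(Br)c3[C@H]2c2cc(OC)cc(OC)c2)cc1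
F5 | step 8 | 12-O-(2,4-dimethoxybenzyl) ether of 13 | COc1ccc([C@@H]2Oc3cc(OCc4ccc(OC)cc4OC)c(C(=O)c4cc(OC)cc(OC)c4)c4c3[C@H]2c2cc(OC)cc(OC)c2[C@@H](c2ccc(OC)cc2OC)C4)cc1
F6 | step 8 | 2',3'-didehydro analogue of 18 (2-(2,4-dimethoxyphenyl)-3-(3,5-dimethoxyphenyl)benzofuran in place of dihydrofuran 2) | COc1ccc([C@@H]2Oc3cc4oc(-c5ccc(OC)cc5OC)c(-c5cc(OC)cc(OC)c5)c4c4c3[C@H]2c2cc(OC)cc(OC)c2[C@@H](c2ccc(OC)cc2OC)C4)cc1
F7 | step 8 | C2' epimer of 18 (cis-2'R,3'S dihydrofuran 2) | COc1ccc([C@@H]2Oc3cc4c(c5c3[C@H]2c2cc(OC)cc(OC)c2[C@@H](c2ccc(OC)cc2OC)C5)[C@H](c2cc(OC)cc(OC)c2)[C@H](c2ccc(OC)cc2OC)O4)cc1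
F0 | step 9 | none | none
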